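**Retrosynthetic overview**

1. Target ⇒ (2E,6E)-C20 allylic alcohol + Meldrum's acid. The malonic half ester is put on last by acylal ring-opening, so no protecting group is needed.
2. C20 alcohol ⇒ cut between C4 (CH2) and C3 (the methyl-bearing olefin carbon). A C16 homoallylic Grignard reagent is added across but-2-yn-1-ol by an alkoxide-directed, iron-catalysed syn-carbomagnesiation; this forms C3–C4, fixes the 2E olefin and delivers C1 as the free alcohol. Enabling feature: the O–C1–C2=C3 array (oxygen on C1, one atom from the trisubstituted C2=C3 olefin whose C3 carries CH3 and the C4 methylene) is the retron of a 2-alkyn-1-ol, and C4 is a primary carbon two atoms from C6=C7, hence a stable homoallylic Grignard carbon. The cyclohexane ring lies six bonds from C4 and takes no part.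
3. C16 bromide ⇒ C13 terminal alkyne, by zirconium-catalysed methylalumination and ethylene oxide opening (6E olefin, C7 methyl, C5 and C4 in one flask).
4. C13 alkyne ⇒ 1-(chloromethyl)-3,3-dimethylcyclohexene + a silylbutynyl Grignard reagent, by copper-catalysed asymmetric SN2' alkylation that sets the only stereocentre and the exocyclic methylene together.
5. Ring order: the single cyclohexane ring is bought with 3-methylcyclohex-2-en-1-one; no ring is formed in the route.

Key step: step 8

Remarks on the chemistry:
- Locants C1–C9 refer to the nona-2,6-dien-1-yl chain (C1 = CH2O).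
- Assumption: the sense of induction of the copper–phosphoramidite catalyst in step 4 is taken to follow that of the parent 1-(chloromethyl)cyclohexene. The ligand enantiomer is chosen to give the (S) ring carbon; the mirror-image ligand is used if the sense proves opposite.

**Route**

Step 1
Reactants: 1 3-methylcyclohex-2-en-1-one
Product: 3 3,3-dimethylcyclohex-1-en-1-yl trifluoromethanesulfonate, via lithium enolate 2 (not isolated)
Conditions: Me2CuLi (from MeLi, CuI), Et2O, 0 °C; then PhNTf2, THF, 0 °C → rt
Reagents that add atoms: methyllithium, C[Li]; N-phenylbis(trifluoromethanesulfonimide), O=S(=O)(N(c1ccccc1)S(=O)(=O)C(F)(F)F)C(F)(F)F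
Why: Cuprate conjugate addition builds the quaternary carbon and leaves the enolate double bond regiospecifically on the side of that carbon, and O-triflation of this enolate (regiospecific enolate trapping) locks it as the enol triflate.

Step 2
Reactants: 3 3,3-dimethylcyclohex-1-en-1-yl trifluoromethanesulfonate
Product: 4 (3,3-dimethylcyclohex-1-en-1-yl)methanol
Conditions: Bu3SnCH2OH, Pd(PPh3)4 (cat.), LiCl, dioxane, 100 °C
Reagents that add atoms: (tributylstannyl)methanol, CCCC[Sn](CCCC)(CCCC)CO
Why: Stille coupling of an enol triflate with a hydroxymethylstannane transfers the CH2OH group in preference to butyl and gives the allylic alcohol in one step.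

Step 3
Reactants: 4 (3,3-dimethylcyclohex-1-en-1-yl)methanol
Product: 6 1-(chloromethyl)-3,3-dimethylcyclohex-1-ene, via mesylate 5 (not isolated)
Conditions: MsCl, 2,4,6-collidine, LiCl, DMF, 0 °C
Reagents that add atoms: lithium chloride, [Li+].[Cl-]
Why: In situ mesylation followed by SN2 displacement with chloride at the primary allylic carbon should give the chloride without allylic transposition.

Step 4
Reactants: 6 1-(chloromethyl)-3,3-dimethylcyclohex-1-ene; 7 (4-bromobut-1-yn-1-yl)trimethylsilane
Product: 9 {4-[(1S)-2,2-dimethyl-6-methylidenecyclohexyl]but-1-yn-1-yl}trimethylsilane, via Grignard reagent 8 (not isolated)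
Conditions: 7, Mg, Et2O, rt; then slow addition to 6, Cu(O2CC4H3S) (copper thiophene-2-carboxylate, cat.), one enantiomer of the 2,2'-binaphthol-derived phosphoramidite of bis[1-(2-methoxyphenyl)ethyl]amine (cat.), CH2Cl2, −78 °C
Reagents that add atoms: none
Why: Copper-catalysed asymmetric allylic alkylation (SN2') of an endocyclic β-substituted allylic chloride with a Grignard reagent delivers the alkyl group to the ring carbon γ to chloride, which turns the ring olefin into the exocyclic methylene, while the chiral phosphoramidite on copper selects the ring face and so sets the (S) stereocentre.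

Step 5
Reactants: 9 {4-[(1S)-2,2-dimethyl-6-methylidenecyclohexyl]but-1-yn-1-yl}trimethylsilane
Product: 10 (2S)-2-(but-3-yn-1-yl)-1,1-dimethyl-3-methylidenecyclohexane
Conditions: K2CO3, MeOH, rt
Reagents that add atoms: none
Why: Base-catalysed methanolysis of the alkynyl C–Si bond (protodesilylation) frees the terminal alkyne and should touch neither the methylene group nor the stereocentre.

Step 6
Reactants: 10 (2S)-2-(but-3-yn-1-yl)-1,1-dimethyl-3-methylidenecyclohexane
Product: 13 (3E)-6-[(1S)-2,2-dimethyl-6-methylidenecyclohexyl]-4-methylhex-3-en-1-ol, via alkenylalane 11 (not isolated), via lithium aluminate 12 (not isolated)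
Conditions: Me3Al, Cp2ZrCl2 (cat.), CH2Cl2, 0 °C → rt; volatiles removed; n-BuLi, hexane–THF, −78 → 0 °C; ethylene oxide, THF, 0 °C → rt; aq. work-up
Reagents that add atoms: trimethylaluminium, C[Al](C)C; ethylene oxide, C1CO1
Why: Negishi zirconium-catalysed methylalumination adds CH3 and aluminium syn across the terminal alkyne (methyl on the internal carbon), and the derived alkenylaluminate opens ethylene oxide with retention, so the 6E olefin and the two-carbon alcohol arm should arise together; the 1,1-disubstituted ring methylene is not a substrate for this carbometalation.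

Step 7
Reactants: 13 (3E)-6-[(1S)-2,2-dimethyl-6-methylidenecyclohexyl]-4-methylhex-3-en-1-ol
Product: 14 (2S)-2-[(3E)-6-bromo-3-methylhex-3-en-1-yl]-1,1-dimethyl-3-methylidenecyclohexane
Conditions: CBr4, PPh3, CH2Cl2, 0 °C
Reagents that add atoms: carbon tetrabromide, BrC(Br)(Br)Br
Why: Appel bromination converts the primary alcohol into the bromide under neutral conditions that should leave both olefins in place.

Step 8
Reactants: 14 (2S)-2-[(3E)-6-bromo-3-methylhex-3-en-1-yl]-1,1-dimethyl-3-methylidenecyclohexane; 15 but-2-yn-1-ol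
Product: 19 (2E,6E)-9-[(1S)-2,2-dimethyl-6-methylidenecyclohexyl]-3,7-dimethylnona-2,6-dien-1-ol, via Grignard reagent 16 (not isolated), via lithium alkoxide 17 (not isolated), via alkenylmagnesium species 18 (not isolated)
Conditions: 14, Mg, THF, rt → 40 °C; separately 15 (2 equiv.), n-BuLi, THF, −78 → 0 °C; Fe(acac)3 (cat.), 1,2-bis(diphenylphosphino)ethane (cat.), 16 added at −20 °C, then 0 °C; aq. NH4Cl
Reagents that add atoms: none
Why: A low-valent alkyliron species formed from Fe(acac)3 and 16 is held by the C1 alkoxide of 17 and adds its alkyl group and the metal syn across C2≡C3, the alkyl going to the distal carbon C3 and the metal to C2; iron-to-magnesium exchange then releases 18, and protonation gives 19. The closest known reaction type is the iron-catalysed, alkoxide-directed carbomagnesiation of 2-alkyn-1-ols with alkyl Grignard reagents. No ring is closed and no stereocentre is made; the element set is the C2=C3 geometry, which should be E because syn addition leaves the C4 methylene and the C2 hydrogen on the same side. The step needs regioselectivity for C3 over C2, which the alkoxide direction secures, and carbometalation must outrun β-hydride elimination of the primary alkyliron, which the bidentate phosphine and low temperature are meant to ensure. It also needs chemoselectivity over the C6=C7 and exocyclic olefins, which carry no directing group and are unactivated. In one operation the bond, the olefin geometry and the C1 oxidation level are delivered from an achiral, unprotected four-carbon alkynol, with the precious C16 reagent limiting.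

Step 9
Reactants: 19 (2E,6E)-9-[(1S)-2,2-dimethyl-6-methylidenecyclohexyl]-3,7-dimethylnona-2,6-dien-1-ol; 20 Meldrum's acid (2,2-dimethyl-1,3-dioxane-4,6-dione)
Product: 21 3-{[(2E,6E)-9-[(1S)-2,2-dimethyl-6-methylidenecyclohexyl]-3,7-dimethylnona-2,6-dien-1-yl]oxy}-3-oxopropanoic acid (target CNP0184126.1)
Conditions: toluene, 90 °C
Reagents that add atoms: none
Why: Alcoholysis of Meldrum's acid (acylal ring-opening with loss of acetone) should give the malonic acid half ester directly, under weakly acidic conditions that leave the stereocentre and the three olefins alone.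

**Compound list**

1 | 3-methylcyclohex-2-en-1-one | CC1=CC(=O)CCC1 | starting material
2 | lithium 3,3-dimethylcyclohex-1-en-1-olate | CC1(C)CCCC([O-])=C1.[Li+] | intermediate
3 | 3,3-dimethylcyclohex-1-en-1-yl trifluoromethanesulfonate | CC1(C)CCCC(OS(=O)(=O)C(F)(F)F)=C1 | intermediate
4 | (3,3-dimethylcyclohex-1-en-1-yl)methanol | CC1(C)CCCC(CO)=C1 | intermediate
5 | (3,3-dimethylcyclohex-1-en-1-yl)methyl methanesulfonate | CC1(C)CCCC(COS(C)(=O)=O)=C1 | intermediate
6 | 1-(chloromethyl)-3,3-dimethylcyclohex-1-ene | CC1(C)CCCC(CCl)=C1 | intermediate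
7 | (4-bromobut-1-yn-1-yl)trimethylsilane | C[Si](C)(C)C#CCCBr | starting material
8 | [4-(trimethylsilyl)but-3-yn-1-yl]magnesium bromide | C[Si](C)(C)C#CCC[Mg]Br | intermediate
9 | {4-[(1S)-2,2-dimethyl-6-methylidenecyclohexyl]but-1-yn-1-yl}trimethylsilane | C=C1CCCC(C)(C)[C@@H]1CCC#C[Si](C)(C)C | intermediate
10 | (2S)-2-(but-3-yn-1-yl)-1,1-dimethyl-3-methylidenecyclohexane | C=C1CCCC(C)(C)[C@@H]1CCC#C | intermediate
11 | [(1E)-4-[(1S)-2,2-dimethyl-6-methylidenecyclohexyl]-2-methylbut-1-en-1-yl]dimethylalane | C=C1CCCC(C)(C)[C@@H]1CC/C(C)=C/[Al](C)C | intermediate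
12 | lithium butyl[(1E)-4-[(1S)-2,2-dimethyl-6-methylidenecyclohexyl]-2-methylbut-1-en-1-yl]dimethylaluminate | C=C1CCCC(C)(C)[C@@H]1CC/C(C)=C/[Al-](C)(C)CCCC.[Li+] | intermediate
13 | (3E)-6-[(1S)-2,2-dimethyl-6-methylidenecyclohexyl]-4-methylhex-3-en-1-ol | C=C1CCCC(C)(C)[C@@H]1CC/C(C)=C/CCO | intermediate
14 | (2S)-2-[(3E)-6-bromo-3-methylhex-3-en-1-yl]-1,1-dimethyl-3-methylidenecyclohexane | C=C1CCCC(C)(C)[C@@H]1CC/C(C)=C/CCBr | intermediate
15 | but-2-yn-1-ol | CC#CCO | starting material
16 | {(3E)-6-[(1S)-2,2-dimethyl-6-methylidenecyclohexyl]-4-methylhex-3-en-1-yl}magnesium bromide | C=C1CCCC(C)(C)[C@@H]1CC/C(C)=C/CC[Mg]Br | intermediate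
17 | lithium but-2-yn-1-olate | CC#CC[O-].[Li+] | intermediate
18 | lithium (2Z,6E)-2-(bromomagnesio)-9-[(1S)-2,2-dimethyl-6-methylidenecyclohexyl]-3,7-dimethylnona-2,6-dien-1-olate (C4 and Mg cis) | C=C1CCCC(C)(C)[C@@H]1CC/C(C)=C/CC/C(C)=C(\[Mg]Br)C[O-].[Li+] | intermediate
19 | (2E,6E)-9-[(1S)-2,2-dimethyl-6-methylidenecyclohexyl]-3,7-dimethylnona-2,6-dien-1-ol | C=C1CCCC(C)(C)[C@@H]1CC/C(C)=C/CC/C(C)=C/CO | intermediate
20 | Meldrum's acid (2,2-dimethyl-1,3-dioxane-4,6-dione) | CC1(C)OC(=O)CC(=O)O1 | starting material
21 | 3-{[(2E,6E)-9-[(1S)-2,2-dimethyl-6-methylidenecyclohexyl]-3,7-dimethylnona-2,6-dien-1-yl]oxy}-3-oxopropanoic acid | C=C1CCCC(C)(C)[C@@H]1CC/C(C)=C/CC/C(C)=C/COC(=O)CC(=O)O | target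

**Step count and risks**

Total step count: 9. Longest linear sequence: 9 steps (1 → 21).

Steps most likely to fail:

1. Step 8 (key step). β-Hydride elimination from the primary alkyliron intermediate may outrun carbometalation. This would divert the Grignard reagent into reduction or hydromagnesiation of the alkyne, and the iron hydride formed could move the exocyclic double bond into the ring. The fallback sets out from bromide 14 and returns at alcohol 19. The Grignard reagent 16 is made as before and transmetalated with CuBr·SMe2 (THF, −78 °C) to the organocopper reagent F1. This adds syn to ethyl but-2-ynoate at −78 °C (conjugate carbocupration of an alkynoate) to give the alkenylcopper adduct F2, which is protonated with MeOH at −78 °C to the ethyl (2E,6E)-dienoate F3. Reduction of F3 with i-Bu2AlH (CH2Cl2, −78 °C) gives 19.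

2. Step 4. The copper-bound alkyl group may attack the unhindered CH2 terminus (SN2) instead of the ring carbon next to the quaternary centre, and facial discrimination at this crowded position may be weak. The fallback sets out from allylic alcohol 4 and returns at silylalkyne 9.
   - Johnson–Claisen rearrangement of 4 (MeC(OEt)3, cat. EtCO2H, 140 °C) gives the racemic ethyl 2-(2,2-dimethyl-6-methylidenecyclohexyl)acetate F4, with the exocyclic methylene and a two-carbon arm in place.
   - Saponification (LiOH, THF–H2O) gives the racemic acid F5.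
   - Activation as the mixed pivalic anhydride F6 (t-BuCOCl, Et3N, THF) and acylation of lithiated (S)-4-benzyl-1,3-oxazolidin-2-one gives two diastereomeric imides. The (1S)-imide F7 is separated by chromatography or crystallisation from its (1R)-diastereomer F8; the configuration is to be assigned by correlation.
   - LiBH4 (THF, H2O, 0 °C) cleaves F7 to the (S)-alcohol F9.
   - I2, PPh3 and imidazole give the iodide F10, and displacement with LiC≡CSiMe3 (THF–DMPU) gives 9.

3. Step 6. The aluminate may transfer butyl or methyl instead of the alkenyl group to the epoxide, or the Lewis-acidic aluminium may open and oligomerise ethylene oxide. The fallback sets out from alkyne 10 and returns at alcohol 13. The alkenylalane 11 from the same methylalumination is quenched with I2 (THF, −30 °C) to the isolable (E)-alkenyl iodide F11. Iodine–lithium exchange (t-BuLi, Et2O, −78 °C) gives the alkenyllithium F12, which opens ethylene oxide (Et2O, −78 → 0 °C) to 13.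

Further compounds
F1 | step 8 | {(3E)-6-[(1S)-2,2-dimethyl-6-methylidenecyclohexyl]-4-methylhex-3-en-1-yl}copper | C=C1CCCC(C)(C)[C@@H]1CC/C(C)=C/CC[Cu]
F2 | step 8 | ethyl (2Z,6E)-2-cuprio-9-[(1S)-2,2-dimethyl-6-methylidenecyclohexyl]-3,7-dimethylnona-2,6-dienoate (C4 and Cu cis) | C=C1CCCC(C)(C)[C@@H]1CC/C(C)=C/CC/C(C)=C(\[Cu])C(=O)OCC
F3 | step 8 | ethyl (2E,6E)-9-[(1S)-2,2-dimethyl-6-methylidenecyclohexyl]-3,7-dimethylnona-2,6-dienoate | C=C1CCCC(C)(C)[C@@H]1CC/C(C)=C/CC/C(C)=C/C(=O)OCC
F4 | step 4 | racemic ethyl 2-(2,2-dimethyl-6-methylidenecyclohexyl)acetate | C=C1CCCC(C)(C)C1CC(=O)OCC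
F5 | step 4 | racemic 2-(2,2-dimethyl-6-methylidenecyclohexyl)acetic acid | C=C1CCCC(C)(C)C1CC(=O)O
F6 | step 4 | racemic 2-(2,2-dimethyl-6-methylidenecyclohexyl)acetic pivalic anhydride | C=C1CCCC(C)(C)C1CC(=O)OC(=O)C(C)(C)C
F7 | step 4 | (4S)-4-benzyl-3-{2-[(1S)-2,2-dimethyl-6-methylidenecyclohexyl]acetyl}-1,3-oxazolidin-2-one | C=C1CCCC(C)(C)[C@@H]1CC(=O)N1C(=O)OC[C@@H]1Cc1ccccc1
F8 | step 4 | (4S)-4-benzyl-3-{2-[(1R)-2,2-dimethyl-6-methylidenecyclohexyl]acetyl}-1,3-oxazolidin-2-one | C=C1CCCC(C)(C)[C@H]1CC(=O)N1C(=O)OC[C@@H]1Cc1ccccc1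
F9 | step 4 | 2-[(1S)-2,2-dimethyl-6-methylidenecyclohexyl]ethan-1-ol | C=C1CCCC(C)(C)[C@@H]1CCO
F10 | step 4 | (2S)-2-(2-iodoethyl)-1,1-dimethyl-3-methylidenecyclohexane | C=C1CCCC(C)(C)[C@@H]1CCI
F11 | step 6 | (2S)-2-[(3E)-4-iodo-3-methylbut-3-en-1-yl]-1,1-dimethyl-3-methylidenecyclohexane | C=C1CCCC(C)(C)[C@@H]1CC/C(C)=C/I
F12 | step 6 | [(1E)-4-[(1S)-2,2-dimethyl-6-methylidenecyclohexyl]-2-methylbut-1-en-1-yl]lithium | C=C1CCCC(C)(C)[C@@H]1CC/C(C)=C/[Li]
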